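**Strategy.** The oxolane is disconnected at O1–C2 and C4–C5 (O1 = ring oxygen, C2 = carbon bearing the 4-alkoxy-3-methoxyphenyl ring, C5 = carbon bearing the 3,4-dimethoxyphenyl ring). Both bonds arise in one operation from veratraldehyde and a (Z)-crotyl reagent carrying two boryl groups on the future C2: a phosphoric acid-catalysed syn-crotylboration forms C4–C5 and sets C4/C5, and oxidation of the remaining alkenyl C–B bond unmasks C2 as an aldehyde that the C5 oxygen closes to a lactol. The step exploits C2 being an O1-flanked, acetal-level carbon: its aryl group (with the complete side chain) and the C3 methyl are relayed later by substrate control.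

Key step: step 3

Assumption: (S)-TRIP is taken to expose the Si face of veratraldehyde to reagent 4, as in phosphoric acid-catalysed allylborations of aryl aldehydes; should the sense be opposite, (R)-TRIP is used.

Step 1
Reactants: 1 bis[(pinacolato)boryl]methane; 2 allyl bromide
Product: 3 2,2'-(but-3-ene-1,1-diyl)bis(4,4,5,5-tetramethyl-1,3,2-dioxaborolane)
Conditions: LiTMP (from TMP, n-BuLi), THF, 0 °C; then 2, 0 °C to rt
Reagents that add atoms: none
Why: Deprotonation between the two boron atoms gives a boron-stabilised carbanion that alkylates allyl bromide by SN2 (alkylation of a lithiated gem-diborylmethane); no stereocentre is formed.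

Step 2
Reactants: 3 2,2'-(but-3-ene-1,1-diyl)bis(4,4,5,5-tetramethyl-1,3,2-dioxaborolane)
Product: 4 (Z)-2,2'-(but-2-ene-1,1-diyl)bis(4,4,5,5-tetramethyl-1,3,2-dioxaborolane)
Conditions: NiCl2(dppp) (5 mol%), Ph2PH (5 mol%), Zn (10 mol%), ZnI2 (10 mol%), CH2Cl2, 0 °C to rt
Reagents that add atoms: none
Why: A Ni–H catalyst moves the terminal double bond by one position through insertion/β-hydride elimination with kinetic Z-selectivity (Z-selective alkene isomerisation), fixing the geometry that later becomes the cis C4-methyl/C5-aryl relationship.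

Step 3
Reactants: 5 3,4-dimethoxybenzaldehyde (veratraldehyde); 4 (Z)-2,2'-(but-2-ene-1,1-diyl)bis(4,4,5,5-tetramethyl-1,3,2-dioxaborolane)
Product: 8 (4R,5S)-5-(3,4-dimethoxyphenyl)-4-methyloxolan-2-ol (lactol; anomer mixture), via homoallylic borate 6 (not isolated), via hydroxy aldehyde 7 (not isolated)
Conditions: (S)-TRIP (5 mol%), 4 Å MS, toluene, −45 °C; then NaBO3·4H2O, THF–H2O, rt
Reagents that add atoms: sodium perborate (used as the tetrahydrate), [Na+].[Na+].O[B-]1(O)OO[B-](O)(O)OO1
Why: The chiral phosphoric acid activates the boronate–aldehyde pair and the γ-carbon of 4 adds through a closed chair (Zimmerman–Traxler-type) transition state, forming C4–C5 and leaving the second boron as an alkenyl boronate on the future C2; perborate then oxidises that C–B bond to the aldehyde, which the C5 oxygen captures to form O1–C2. The closest known reaction type is the phosphoric acid-catalysed enantioselective crotylboration of aryl aldehydes with α-boryl (gem-diboryl) crotylboronates followed by oxidative work-up, i.e. a homoaldol equivalent. The oxolane closes by 5-exo-trig addition of the secondary hydroxyl to the aldehyde (reversible hemiacetalisation to the favoured five-membered lactol). C5 (S) is set by the catalyst through Si-face attack on the aldehyde; C4 (R) follows from the Z geometry of 4 in the chair transition state (syn adduct, methyl cis to aryl on the ring); the anomeric C2 stays a mixture because it is planarised later. The step needs γ-regioselectivity and syn-selectivity, secured by the cyclic transition state and the Z-alkene, and chemoselective oxidation of the alkenyl C–B bond, secured by a mild nucleophilic oxidant that leaves the electron-rich arene and the benzylic C–O bond untouched.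

Step 4
Reactants: 8 (4R,5S)-5-(3,4-dimethoxyphenyl)-4-methyloxolan-2-ol
Product: 9 (4R,5S)-5-(3,4-dimethoxyphenyl)-4-methyloxolan-2-one
Conditions: TEMPO (10 mol%), PhI(OAc)2, CH2Cl2, rt
Reagents that add atoms: none
Why: Oxoammonium (TEMPO/PhI(OAc)2) oxidation of the hemiacetal hydroxyl gives the γ-lactone without touching C4 and C5 (lactol-to-lactone oxidation).

Step 5
Reactants: 9 (4R,5S)-5-(3,4-dimethoxyphenyl)-4-methyloxolan-2-one
Product: 10 (3R,4R,5S)-5-(3,4-dimethoxyphenyl)-3,4-dimethyloxolan-2-one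
Conditions: LiHMDS, THF, −78 °C; MeI, −78 to −40 °C
Reagents that add atoms: iodomethane, CI
Why: Lithium enolate alkylation should occur anti to the adjacent C4 methyl, which shares a face with the C5 aryl group, so the new C3 methyl is trans to C4-Me, i.e. (3R) (substrate-controlled lactone α-methylation).

Step 6
Reactants: 10 (3R,4R,5S)-5-(3,4-dimethoxyphenyl)-3,4-dimethyloxolan-2-one
Product: 12 (3R,4R,5S)-2-(benzenesulfonyl)-5-(3,4-dimethoxyphenyl)-3,4-dimethyloxolane (anomer mixture), via lactol 11 (not isolated)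
Conditions: DIBAL-H, CH2Cl2, −78 °C, Rochelle salt work-up; then PhSO2H, CaCl2, CH2Cl2, rt
Reagents that add atoms: benzenesulfinic acid, O=S(O)c1ccccc1
Why: DIBAL-H half-reduction stops at the lactol, whose anomeric hydroxyl is exchanged for benzenesulfinate via the oxocarbenium ion under dehydrating conditions (formation of a 2-sulfonyl cyclic ether); the anomeric configuration is irrelevant.

Step 7
Reactants: 13 4-bromo-2-methoxyphenol; 14 ethyl (S)-lactate
Product: 15 ethyl (2R)-2-(4-bromo-2-methoxyphenoxy)propanoate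
Conditions: PPh3, DIAD, THF, 0 °C to rt
Reagents that add atoms: none
Why: Mitsunobu reaction; SN2 displacement of the activated lactate hydroxyl by the phenol proceeds with inversion and gives the (R)-aryl ether.

Step 8
Reactants: 15 ethyl (2R)-2-(4-bromo-2-methoxyphenoxy)propanoate; 16 3,4-dimethoxyphenylmagnesium bromide (commercial THF solution)
Product: 18 (2R)-2-(4-bromo-2-methoxyphenoxy)-1-(3,4-dimethoxyphenyl)propan-1-one, via Weinreb amide 17 (not isolated)
Conditions: MeNHOMe·HCl, i-PrMgCl, THF, −20 °C; then 16, −20 to 0 °C; aq. NH4Cl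
Reagents that add atoms: none
Why: One-pot Weinreb ketone synthesis; the ester is converted in situ into the N-methoxy-N-methylamide, whose chelated tetrahedral adduct with the aryl Grignard reagent releases the ketone only on work-up, at low temperature to keep the α-aryloxy stereocentre intact.

Step 9
Reactants: 18 (2R)-2-(4-bromo-2-methoxyphenoxy)-1-(3,4-dimethoxyphenyl)propan-1-one
Product: 19 (1R,2R)-2-(4-bromo-2-methoxyphenoxy)-1-(3,4-dimethoxyphenyl)propan-1-ol
Conditions: (R)-2-methyl-CBS-oxazaborolidine (20 mol%), BH3·SMe2, THF, −20 °C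
Reagents that add atoms: none
Why: Corey–Bakshi–Shibata reduction; the (R)-oxazaborolidine should deliver hydride to the face of the aryl ketone that gives the (1R)-carbinol, matched with the Felkin–Anh preference of the α-aryloxy ketone, so the threo (1R,2R) alcohol is expected.

Step 10
Reactants: 19 (1R,2R)-2-(4-bromo-2-methoxyphenoxy)-1-(3,4-dimethoxyphenyl)propan-1-ol
Product: 20 [(1R,2R)-2-(4-bromo-2-methoxyphenoxy)-1-(3,4-dimethoxyphenyl)propoxy](tert-butyl)dimethylsilane
Conditions: TBSCl, imidazole, DMF, rt to 40 °C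
Reagents that add atoms: tert-butyldimethylsilyl chloride, CC(C)(C)[Si](C)(C)Cl
Why: Silylation of the secondary benzylic alcohol (TBS ether formation) masks the hydroxyl for the organometallic step.

Step 11
Reactants: 20 [(1R,2R)-2-(4-bromo-2-methoxyphenoxy)-1-(3,4-dimethoxyphenyl)propoxy](tert-butyl)dimethylsilane (2 equiv); 12 (3R,4R,5S)-2-(benzenesulfonyl)-5-(3,4-dimethoxyphenyl)-3,4-dimethyloxolane
Product: 24 (1R,2R)-1-(3,4-dimethoxyphenyl)-2-{4-[(2S,3R,4R,5S)-5-(3,4-dimethoxyphenyl)-3,4-dimethyloxolan-2-yl]-2-methoxyphenoxy}propan-1-ol (target), via aryllithium 21 (not isolated), via arylzinc bromide 22 (not isolated), via silyl ether 23 (not isolated)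
Conditions: t-BuLi (2 equiv per 20), THF, −78 °C; ZnBr2, −78 to 0 °C; then 12, THF, rt; aqueous work-up; then TBAF, THF, rt on the crude silyl ether
Reagents that add atoms: none
Why: Bromine–lithium exchange and transmetalation give an arylzinc reagent, and zinc-assisted ionisation of the sulfone generates the cyclic oxocarbenium ion, to which the aryl group should add cis to the C3 methyl and anti to the face carrying the C4 methyl and C5 aryl (arylzinc addition to a 2-sulfonyl cyclic ether), setting C2 (S) before fluoride removes the silyl group.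

**Compound list**

1 | bis[(pinacolato)boryl]methane (2,2'-methylenebis(4,4,5,5-tetramethyl-1,3,2-dioxaborolane)) | CC1(C)OB(CB2OC(C)(C)C(C)(C)O2)OC1(C)C | starting material
2 | allyl bromide | C=CCBr | starting material
3 | 2,2'-(but-3-ene-1,1-diyl)bis(4,4,5,5-tetramethyl-1,3,2-dioxaborolane) | C=CCC(B1OC(C)(C)C(C)(C)O1)B1OC(C)(C)C(C)(C)O1 | intermediate
4 | (Z)-2,2'-(but-2-ene-1,1-diyl)bis(4,4,5,5-tetramethyl-1,3,2-dioxaborolane) | C/C=C\C(B1OC(C)(C)C(C)(C)O1)B1OC(C)(C)C(C)(C)O1 | intermediate
5 | 3,4-dimethoxybenzaldehyde (veratraldehyde) | COc1ccc(C=O)cc1OC | starting material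
6 | pinacol borate of (1S,2R,3E)-1-(3,4-dimethoxyphenyl)-2-methyl-4-(pinacolboryl)but-3-en-1-ol | COc1ccc([C@@H](OB2OC(C)(C)C(C)(C)O2)[C@H](C)/C=C/B2OC(C)(C)C(C)(C)O2)cc1OC | intermediate
7 | (3R,4S)-4-(3,4-dimethoxyphenyl)-4-hydroxy-3-methylbutanal | COc1ccc([C@@H](O)[C@H](C)CC=O)cc1OC | intermediate
8 | (4R,5S)-5-(3,4-dimethoxyphenyl)-4-methyloxolan-2-ol (anomer mixture) | OC1O[C@H](c2ccc(OC)c(OC)c2)[C@H](C)C1 | intermediate
9 | (4R,5S)-5-(3,4-dimethoxyphenyl)-4-methyloxolan-2-one | O=C1O[C@H](c2ccc(OC)c(OC)c2)[C@H](C)C1 | intermediate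
10 | (3R,4R,5S)-5-(3,4-dimethoxyphenyl)-3,4-dimethyloxolan-2-one | O=C1O[C@H](c2ccc(OC)c(OC)c2)[C@H](C)[C@H]1C | intermediate
11 | (3R,4R,5S)-5-(3,4-dimethoxyphenyl)-3,4-dimethyloxolan-2-ol (anomer mixture) | OC1O[C@H](c2ccc(OC)c(OC)c2)[C@H](C)[C@H]1C | intermediate
12 | (3R,4R,5S)-2-(benzenesulfonyl)-5-(3,4-dimethoxyphenyl)-3,4-dimethyloxolane (anomer mixture) | O=S(=O)(c1ccccc1)C1O[C@H](c2ccc(OC)c(OC)c2)[C@H](C)[C@H]1C | intermediate
13 | 4-bromo-2-methoxyphenol | COc1cc(Br)ccc1O | starting material
14 | ethyl (S)-lactate | CCOC(=O)[C@H](C)O | starting material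
15 | ethyl (2R)-2-(4-bromo-2-methoxyphenoxy)propanoate | CCOC(=O)[C@@H](C)Oc1ccc(Br)cc1OC | intermediate
16 | 3,4-dimethoxyphenylmagnesium bromide | COc1ccc([Mg]Br)cc1OC | starting material
17 | (2R)-2-(4-bromo-2-methoxyphenoxy)-N-methoxy-N-methylpropanamide | CON(C)C(=O)[C@@H](C)Oc1ccc(Br)cc1OC | intermediate
18 | (2R)-2-(4-bromo-2-methoxyphenoxy)-1-(3,4-dimethoxyphenyl)propan-1-one | COc1ccc(C(=O)[C@@H](C)Oc2ccc(Br)cc2OC)cc1OC | intermediate
19 | (1R,2R)-2-(4-bromo-2-methoxyphenoxy)-1-(3,4-dimethoxyphenyl)propan-1-ol | COc1ccc([C@@H](O)[C@@H](C)Oc2ccc(Br)cc2OC)cc1OC | intermediate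
20 | [(1R,2R)-2-(4-bromo-2-methoxyphenoxy)-1-(3,4-dimethoxyphenyl)propoxy](tert-butyl)dimethylsilane | COc1ccc([C@@H](O[Si](C)(C)C(C)(C)C)[C@@H](C)Oc2ccc(Br)cc2OC)cc1OC | intermediate
21 | aryllithium from 20 (Li in place of Br) | COc1ccc([C@@H](O[Si](C)(C)C(C)(C)C)[C@@H](C)Oc2ccc([Li])cc2OC)cc1OC | intermediate
22 | arylzinc bromide from 21 (ZnBr in place of Li) | COc1ccc([C@@H](O[Si](C)(C)C(C)(C)C)[C@@H](C)Oc2ccc([Zn]Br)cc2OC)cc1OC | intermediate
23 | O-TBS ether of the target | COc1ccc([C@@H](O[Si](C)(C)C(C)(C)C)[C@@H](C)Oc2ccc([C@H]3O[C@H](c4ccc(OC)c(OC)c4)[C@H](C)[C@H]3C)cc2OC)cc1OC | intermediate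
24 | (1R,2R)-1-(3,4-dimethoxyphenyl)-2-{4-[(2S,3R,4R,5S)-5-(3,4-dimethoxyphenyl)-3,4-dimethyloxolan-2-yl]-2-methoxyphenoxy}propan-1-ol | COc1ccc([C@@H](O)[C@@H](C)Oc2ccc([C@H]3O[C@H](c4ccc(OC)c(OC)c4)[C@H](C)[C@H]3C)cc2OC)cc1OC | target

**Totals.** Total step count: 11. Longest linear sequence: 7 steps (steps 1–6 and 11); the side-chain arm (steps 7–10) joins in step 11.

**Steps most likely to fail**

Step 3. The syn- and enantioselectivity may erode, through loss of Z geometry in reagent 4 by 1,3-boryl migration or through an uncatalysed background addition to the electron-rich aldehyde. The fallback sets out from 5 and returns at 9. Aldehyde 5 would be syn-crotylated with the commercially available chiral diamine-derived (Z)-crotylsilane reagent (Sc(OTf)3 catalysis, enantiomer chosen for the 1S,2R product) to give (1S,2R)-1-(3,4-dimethoxyphenyl)-2-methylbut-3-en-1-ol F1. Hydroboration with 9-BBN and alkaline peroxide oxidation would give (1S,2R)-1-(3,4-dimethoxyphenyl)-2-methylbutane-1,4-diol F2. TEMPO/PhI(OAc)2 oxidative lactonisation would then give lactone 9.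

Step 11. The bulky, functionalised arylzinc reagent may add sluggishly or with poor facial selectivity to the oxocarbenium ion, and the advanced bromide 20 is consumed in excess. The fallback sets out from 12 and returns at 24, building the side chain on the core instead. [4-(Benzyloxy)-3-methoxyphenyl]zinc bromide F3, made from commercial 1-(benzyloxy)-4-bromo-2-methoxybenzene with Mg then ZnBr2, would add to 12 to give (2S,3R,4R,5S)-2-[4-(benzyloxy)-3-methoxyphenyl]-5-(3,4-dimethoxyphenyl)-3,4-dimethyloxolane F4. Hydrogenolysis (H2, Pd/C) would give the phenol 4-[(2S,3R,4R,5S)-5-(3,4-dimethoxyphenyl)-3,4-dimethyloxolan-2-yl]-2-methoxyphenol F5. A Mitsunobu reaction with commercial (S)-2-hydroxy-N-methoxy-N-methylpropanamide would give the (R)-configured Weinreb amide F6. Addition of 16 would give the aryl ketone F7, and Corey–Bakshi–Shibata reduction under the conditions of step 9 would give 24.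

Step 8. The α-aryloxy stereocentre may partly epimerise by enolisation under the basic magnesium amide and Grignard conditions. The fallback sets out from 15 and returns at 19, bypassing the ketone. DIBAL-H at −78 °C would reduce 15 to (2R)-2-(4-bromo-2-methoxyphenoxy)propanal F8, used at once. Chelation-controlled addition of 16 (MgBr2·OEt2, CH2Cl2, −78 °C, Cram-chelate model) should give the threo alcohol 19 directly.

**Further compounds**

F1 | step 3 | (1S,2R)-1-(3,4-dimethoxyphenyl)-2-methylbut-3-en-1-ol | COc1ccc([C@@H](O)[C@H](C)C=C)cc1OC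
F2 | step 3 | (1S,2R)-1-(3,4-dimethoxyphenyl)-2-methylbutane-1,4-diol | COc1ccc([C@@H](O)[C@H](C)CCO)cc1OC
F3 | step 11 | [4-(benzyloxy)-3-methoxyphenyl]zinc bromide | COc1cc([Zn]Br)ccc1OCc1ccccc1
F4 | step 11 | (2S,3R,4R,5S)-2-[4-(benzyloxy)-3-methoxyphenyl]-5-(3,4-dimethoxyphenyl)-3,4-dimethyloxolane | COc1cc([C@H]2O[C@H](c3ccc(OC)c(OC)c3)[C@H](C)[C@H]2C)ccc1OCc1ccccc1
F5 | step 11 | 4-[(2S,3R,4R,5S)-5-(3,4-dimethoxyphenyl)-3,4-dimethyloxolan-2-yl]-2-methoxyphenol | COc1cc([C@H]2O[C@H](c3ccc(OC)c(OC)c3)[C@H](C)[C@H]2C)ccc1O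
F6 | step 11 | (2R)-2-{4-[(2S,3R,4R,5S)-5-(3,4-dimethoxyphenyl)-3,4-dimethyloxolan-2-yl]-2-methoxyphenoxy}-N-methoxy-N-methylpropanamide | CON(C)C(=O)[C@@H](C)Oc1ccc([C@H]2O[C@H](c3ccc(OC)c(OC)c3)[C@H](C)[C@H]2C)cc1OC
F7 | step 11 | (2R)-1-(3,4-dimethoxyphenyl)-2-{4-[(2S,3R,4R,5S)-5-(3,4-dimethoxyphenyl)-3,4-dimethyloxolan-2-yl]-2-methoxyphenoxy}propan-1-one | COc1ccc(C(=O)[C@@H](C)Oc2ccc([C@H]3O[C@H](c4ccc(OC)c(OC)c4)[C@H](C)[C@H]3C)cc2OC)cc1OC
F8 | step 8 | (2R)-2-(4-bromo-2-methoxyphenoxy)propanal | O=C[C@@H](C)Oc1ccc(Br)cc1OC
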